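**Retrosynthetic overview** (prostanoid numbering: C1 ester carbon, C7 acetoxy carbon, ring C8–C12 with C9 ketone, C10 chlorine, C12 carbinol, C13–C20 octenyl chain)

- The strategy rests on one feature: on the five-membered ring C8–C12 the tertiary hydroxyl on C12 is cis to carbon C7 on the neighbouring ring carbon C8, which is the retron of a cis-fused β-lactone between O12 and a C7 carboxyl.
- Late stage: the C7 acetate, the C10 chlorine and the C10=C11 double bond are added to a C9 ketone released from a dioxolane. The C6–C7 bond comes from an acetylide and a C7 Weinreb amide made by opening the lactone; C7 is set by a catalyst-controlled ynone reduction and C5=C6 by semihydrogenation.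
- Key disconnection C8–C12: an achiral keto acid is closed by a chiral Lewis base to the bicyclic lactone. The cyclopentane (C8–C12) forms first and the oxetanone (O12–C7) directly after, in the same operation; no other ring is formed, and the oxetanone is opened again one step later.
- The keto acid is built from methyl acetoacetate (C7–C10), allyl bromide (C11–C13) and 1-heptyne (C14–C20). The C14–C15 triple bond is reduced to the Z alkene before the C12 ketone is made, because a β,γ-acetylenic ketone would isomerise to the allenyl ketone under the amine base of the key step.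
- C1–C6 is brought in as 6,6,6-trimethoxyhex-1-yne, so that the acetylide carries no electrophilic ester.

Key step: step 8

Assumption: (S)-homobenzotetramisole is taken to be the catalyst enantiomer that leads to the (1R,5S)-lactone; if the sense of induction is the opposite, the (R)-catalyst is used and nothing else changes.

**Route**

Step 1
Reactants: 1 methyl acetoacetate; 2 allyl bromide
Product: 4 methyl 3-oxohept-6-enoate, via acetoacetate dianion 3 (not isolated)
Conditions: NaH, THF, 0 °C; n-BuLi, 0 °C; then 2, 0 °C → rt; aq. HCl work-up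
Reagents that add atoms: allyl bromide (2), C=CCBr
Why: Dianion γ-alkylation of a β-keto ester (Weiler alkylation): after the second deprotonation the terminal carbon is the most nucleophilic site, so allyl bromide forms C10–C11 there and not at C8.

Step 2
Reactants: 4 methyl 3-oxohept-6-enoate
Product: 5 methyl 2-[2-(but-3-en-1-yl)-1,3-dioxolan-2-yl]acetate
Conditions: HOCH2CH2OH, p-TsOH·H2O (cat.), benzene, reflux, Dean–Stark
Reagents that add atoms: ethylene glycol, OCCO
Why: Acid-catalysed ketalisation with azeotropic removal of water masks the C9 ketone as a dioxolane, so that later only the C12 ketone is electrophilic and the acid is not a β-keto acid.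

Step 3
Reactants: 5 methyl 2-[2-(but-3-en-1-yl)-1,3-dioxolan-2-yl]acetate
Product: 6 methyl 2-{2-[2-(oxiran-2-yl)ethyl]-1,3-dioxolan-2-yl}acetate (racemic)
Conditions: mCPBA, CH2Cl2, 0 °C → rt
Reagents that add atoms: mCPBA, OOC(=O)c1cccc(Cl)c1
Why: Prilezhaev epoxidation of the only alkene; the racemic C12 centre does not matter because it becomes the C12 ketone in step 7.

Step 4
Reactants: 6 methyl 2-{2-[2-(oxiran-2-yl)ethyl]-1,3-dioxolan-2-yl}acetate; 7 1-heptyne
Product: 9 methyl 2-[2-(3-hydroxyundec-5-yn-1-yl)-1,3-dioxolan-2-yl]acetate (racemic), via lithium heptynide 8 (not isolated)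
Conditions: 7, n-BuLi, THF, −78 °C; BF3·OEt2; then 6, −78 °C
Reagents that add atoms: 1-heptyne (7), CCCCCC#C
Why: BF3-assisted opening of a terminal epoxide by a lithium acetylide (Yamaguchi alkynylation) takes place at the unsubstituted carbon C13 and forms C13–C14, while ester and dioxolane should be inert at −78 °C.

Step 5
Reactants: 9 methyl 2-[2-(3-hydroxyundec-5-yn-1-yl)-1,3-dioxolan-2-yl]acetate
Product: 10 methyl 2-{2-[(5Z)-3-hydroxyundec-5-en-1-yl]-1,3-dioxolan-2-yl}acetate (racemic)
Conditions: H2 (1 atm), Pd/CaCO3 poisoned with Pb(OAc)2, quinoline, EtOAc, rt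
Reagents that add atoms: none
Why: Lindlar semihydrogenation adds hydrogen syn and should stop at the 14Z alkene, which is set now so that the later C12 ketone is a skipped enone and not a base-labile β,γ-ynone.

Step 6
Reactants: 10 methyl 2-{2-[(5Z)-3-hydroxyundec-5-en-1-yl]-1,3-dioxolan-2-yl}acetate
Product: 11 2-{2-[(5Z)-3-hydroxyundec-5-en-1-yl]-1,3-dioxolan-2-yl}acetic acid (racemic)
Conditions: LiOH, THF/H2O, 0 °C → rt; then 1 M HCl to pH 4, 0 °C
Reagents that add atoms: lithium hydroxide, [Li+].[OH-]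
Why: Saponification is run before the alcohol is oxidised, so that no β,γ-unsaturated ketone meets hydroxide, and the dioxolane should survive the brief cold acidification.

Step 7
Reactants: 11 2-{2-[(5Z)-3-hydroxyundec-5-en-1-yl]-1,3-dioxolan-2-yl}acetic acid
Product: 12 2-{2-[(5Z)-3-oxoundec-5-en-1-yl]-1,3-dioxolan-2-yl}acetic acid, i.e. (8Z)-3,3-(ethylenedioxy)-6-oxotetradec-8-enoic acid (achiral)
Conditions: Dess–Martin periodinane, pyridine, CH2Cl2, 0 °C → rt
Reagents that add atoms: none
Why: Dess–Martin oxidation under pyridine buffering converts the secondary alcohol into the C12 ketone without moving the 14Z double bond into conjugation and tolerates the free acid.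

Step 8
Reactants: 12 (8Z)-3,3-(ethylenedioxy)-6-oxotetradec-8-enoic acid
Product: 15 (1R,5S)-5-[(2Z)-oct-2-en-1-yl]spiro[6-oxabicyclo[3.2.0]heptane-2,2'-[1,3]dioxolan]-7-one, via mixed tosyl anhydride 13 (not isolated), via acyl isothiouronium tosylate 14 (not isolated)
Conditions: TsCl, (S)-homobenzotetramisole (20 mol %), LiCl, i-Pr2NEt, CH2Cl2, 23 °C, slow addition of 12
Reagents that add atoms: none
Why: This is a nucleophile-catalysed aldol–lactonisation of a keto acid, a known way to bicyclic β-lactones: TsCl activates the acid as mixed anhydride 13, the isothiourea is acylated to 14, and i-Pr2NEt removes a C8 proton to give the catalyst-bound ammonium enolate. Its carbon C8 adds to the LiCl-activated C12 ketone in a 5-(enolexo)-exo-trig aldol closure that forms the C8–C12 bond and the cyclopentane (C8–C9–C10–C11–C12). The tertiary C12 alkoxide then attacks the acyl isothiouronium carbon C7 in a 4-exo-trig closure that forms the oxetanone and releases the catalyst. C8 is set by the stereocentre of the catalyst, whose phenyl group shields one face of the enolate, and C12 follows because only the aldolate with O12 cis to C7 can lactonise, so the catalyst fixes the absolute and the ring fusion the relative configuration. The step needs enantioface selection (the substrate is achiral, so the catalyst alone controls it), enolisation at C8 only (only C8 is α to the acyl ammonium and C9 is blocked as the dioxolane) and an aldol that outruns migration of the 14Z double bond or opening of the dioxolane by the enolate (slow addition of 12 and irreversible lactonisation should secure this).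

Step 9
Reactants: 15 (1R,5S)-5-[(2Z)-oct-2-en-1-yl]spiro[6-oxabicyclo[3.2.0]heptane-2,2'-[1,3]dioxolan]-7-one
Product: 16 (6R,7S)-7-hydroxy-N-methoxy-N-methyl-7-[(2Z)-oct-2-en-1-yl]-1,4-dioxaspiro[4.4]nonane-6-carboxamide
Conditions: MeNH(OMe)·HCl, i-PrMgCl, THF, −20 → 0 °C
Reagents that add atoms: N,O-dimethylhydroxylamine hydrochloride, CNOC.Cl
Why: Aminolysis of the strained lactone by the chloromagnesium amide (Weinreb amide formation) can only go by acyl–oxygen cleavage because C12 is quaternary, so C8 and C12 keep their configuration.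

Step 10
Reactants: 16 (6R,7S)-7-hydroxy-N-methoxy-N-methyl-7-[(2Z)-oct-2-en-1-yl]-1,4-dioxaspiro[4.4]nonane-6-carboxamide
Product: 17 (6R,7S)-7-[(tert-butyldimethylsilyl)oxy]-N-methoxy-N-methyl-7-[(2Z)-oct-2-en-1-yl]-1,4-dioxaspiro[4.4]nonane-6-carboxamide
Conditions: TBSOTf, 2,6-lutidine, CH2Cl2, 0 °C → rt
Reagents that add atoms: TBSOTf, CC(C)(C)[Si](C)(C)OS(=O)(=O)C(F)(F)F
Why: Silylation of the tertiary alcohol with a silyl triflate protects O12, so that neither retro-aldol cleavage of C8–C12 nor oxa-Michael closure onto the later ynone can occur.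

Step 11
Reactants: 18 4-bromo-1,1,1-trimethoxybutane; 19 lithium acetylide–ethylenediamine complex (LiC≡CH·H2NCH2CH2NH2)
Product: 20 6,6,6-trimethoxyhex-1-yne
Conditions: DMSO, 10 °C → rt
Reagents that add atoms: lithium acetylide–ethylenediamine complex (19), [Li]C#C.NCCN
Why: SN2 alkylation of lithium acetylide by a primary bromide in DMSO; the ortho ester is inert to the acetylide and keeps C1 at the acid oxidation level in a form that an organolithium cannot attack.

Step 12
Reactants: 17 (6R,7S)-7-[(tert-butyldimethylsilyl)oxy]-N-methoxy-N-methyl-7-[(2Z)-oct-2-en-1-yl]-1,4-dioxaspiro[4.4]nonane-6-carboxamide; 20 6,6,6-trimethoxyhex-1-yne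
Product: 23 methyl 7-{7-[(tert-butyldimethylsilyl)oxy]-7-[(2Z)-oct-2-en-1-yl]-1,4-dioxaspiro[4.4]nonan-6-yl}-7-oxohept-5-ynoate (ring configuration as in 17), via lithium trimethoxyhexynide 21 (not isolated), via ortho ester ynone 22 (not isolated)
Conditions: 20, n-BuLi, THF, −78 °C; then 17, −78 → 0 °C; aq. NH4Cl; then aq. NaHSO4 (pH 3), THF, 0 °C
Reagents that add atoms: 6,6,6-trimethoxyhex-1-yne (20), COC(OC)(OC)CCCC#C; water, O
Why: Weinreb ketone synthesis: the acetylide adds once to a chelated tetrahedral adduct that collapses to the ynone only on quench, and the mild acid of the work-up hydrolyses the trimethyl ortho ester to the C1 methyl ester while dioxolane and silyl ether should remain.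

Step 13
Reactants: 23 methyl 7-{7-[(tert-butyldimethylsilyl)oxy]-7-[(2Z)-oct-2-en-1-yl]-1,4-dioxaspiro[4.4]nonan-6-yl}-7-oxohept-5-ynoate
Product: 24 methyl (7R)-7-{7-[(tert-butyldimethylsilyl)oxy]-7-[(2Z)-oct-2-en-1-yl]-1,4-dioxaspiro[4.4]nonan-6-yl}-7-hydroxyhept-5-ynoate (ring configuration as in 17)
Conditions: Ru[(R,R)-TsNCH(Ph)CH(Ph)NH](η6-p-cymene) (5 mol %), i-PrOH, rt
Reagents that add atoms: none
Why: Noyori asymmetric transfer hydrogenation of an α,β-acetylenic ketone under base-free conditions, in which the (R,R)-ligand should direct hydride to the carbonyl face that gives the 7R carbinol (alkynyl ranks above C8 here), the same spatial arrangement that is named 7S in the target, with the catalyst and not the ring controlling the new centre.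

Step 14
Reactants: 24 methyl (7R)-7-{7-[(tert-butyldimethylsilyl)oxy]-7-[(2Z)-oct-2-en-1-yl]-1,4-dioxaspiro[4.4]nonan-6-yl}-7-hydroxyhept-5-ynoate
Product: 25 methyl (5Z,7S)-7-{7-[(tert-butyldimethylsilyl)oxy]-7-[(2Z)-oct-2-en-1-yl]-1,4-dioxaspiro[4.4]nonan-6-yl}-7-hydroxyhept-5-enoate
Conditions: H2 (1 atm), Pd/CaCO3 poisoned with Pb(OAc)2, quinoline, EtOAc, rt
Reagents that add atoms: none
Why: Lindlar semihydrogenation of the propargylic alcohol gives the 5Z alkene by syn addition and should leave the disubstituted 14Z alkene untouched.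

Step 15
Reactants: 25 methyl (5Z,7S)-7-{7-[(tert-butyldimethylsilyl)oxy]-7-[(2Z)-oct-2-en-1-yl]-1,4-dioxaspiro[4.4]nonan-6-yl}-7-hydroxyhept-5-enoate
Product: 26 methyl (5Z,7S)-7-[(tert-butyldimethylsilyl)oxy]-7-{7-[(tert-butyldimethylsilyl)oxy]-7-[(2Z)-oct-2-en-1-yl]-1,4-dioxaspiro[4.4]nonan-6-yl}hept-5-enoate
Conditions: TBSOTf, 2,6-lutidine, CH2Cl2, −78 → 0 °C
Reagents that add atoms: TBSOTf, CC(C)(C)[Si](C)(C)OS(=O)(=O)C(F)(F)F
Why: Silylation of the secondary allylic alcohol, so that both oxygens β to the coming C9 ketone are poor leaving groups and carry no acidic proton.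

Step 16
Reactants: 26 methyl (5Z,7S)-7-[(tert-butyldimethylsilyl)oxy]-7-{7-[(tert-butyldimethylsilyl)oxy]-7-[(2Z)-oct-2-en-1-yl]-1,4-dioxaspiro[4.4]nonan-6-yl}hept-5-enoate
Product: 27 bis-silyl C9 ketone: methyl (5Z,7S)-7-[(tert-butyldimethylsilyl)oxy]-7-{(1R,2S)-2-[(tert-butyldimethylsilyl)oxy]-2-[(2Z)-oct-2-en-1-yl]-5-oxocyclopentyl}hept-5-enoate
Conditions: PPTS, acetone/H2O (10:1), 55 °C
Reagents that add atoms: water, O
Why: Acid-catalysed hydrolysis of the dioxolane frees the C9 ketone under conditions that the two TBS ethers should tolerate and that are too mild to eliminate a β-silyloxy group.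

Step 17
Reactants: 27 bis-silyl C9 ketone
Product: 29 10-chloro ketone: methyl (5Z,7S)-7-[(tert-butyldimethylsilyl)oxy]-7-{2-[(tert-butyldimethylsilyl)oxy]-4-chloro-2-[(2Z)-oct-2-en-1-yl]-5-oxocyclopentyl}hept-5-enoate (both C10 epimers; C8 and C12 as in 27), via silyl enol ether 28 (not isolated)
Conditions: Me3SiCl, LiN(SiMe3)2, THF, −78 °C; then NCS, THF, 0 °C
Reagents that add atoms: N-chlorosuccinimide, ClN1C(=O)CCC1=O
Why: Kinetic deprotonation by the hindered amide takes the C10 methylene and not the C8 methine between two substituted carbons, the enolate is trapped in situ as 28, and NCS chlorinates this electron-rich enol ether at C10 (α-chlorination through a silyl enol ether) much faster than the isolated Z alkenes, both C10 epimers being usable.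

Step 18
Reactants: 29 10-chloro ketone
Product: 33 bis-silyl chloro enone: methyl (5Z,7S)-7-[(tert-butyldimethylsilyl)oxy]-7-{(1R,2S)-2-[(tert-butyldimethylsilyl)oxy]-4-chloro-2-[(2Z)-oct-2-en-1-yl]-5-oxocyclopent-3-en-1-yl}hept-5-enoate, via lithium chloro enolate 30 (not isolated), via chloro selenide 31 (not isolated), via selenoxide 32 (not isolated)
Conditions: LiN(SiMe3)2, THF, −78 °C; PhSeCl, −78 °C; then mCPBA, CH2Cl2, −78 °C; i-Pr2NH, −78 → 0 °C
Reagents that add atoms: none
Why: Selenoxide route to an α-substituted enone: the α-chloro proton on C10 is the most acidic, the enolate is selenenylated on carbon, and the selenoxide undergoes syn elimination with a C11 hydrogen, the only β-hydrogen, to give C10=C11 with chlorine on C10.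

Step 19
Reactants: 33 bis-silyl chloro enone
Product: 34 7-O-deacetylpunaglandin 8: methyl (5Z,7S)-7-{(1R,2S)-4-chloro-2-hydroxy-2-[(2Z)-oct-2-en-1-yl]-5-oxocyclopent-3-en-1-yl}-7-hydroxyhept-5-enoate
Conditions: HF (48 % aq.), MeCN, 0 °C → rt
Reagents that add atoms: none
Why: Acidic fluoride cleavage of both silyl ethers; the absence of base avoids retro-aldol opening and loss of the C7 oxygen, and the C12 carbinol of a 4-hydroxycyclopent-2-enone does not ionise.

Step 20
Reactants: 34 7-O-deacetylpunaglandin 8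
Product: 35 punaglandin 8 (7S,8R,12S in prostanoid numbering)
Conditions: Ac2O, pyridine, CH2Cl2, 0 °C
Reagents that add atoms: acetic anhydride, CC(=O)OC(C)=O
Why: Acylation of the secondary allylic C7 hydroxyl; the hindered tertiary C12 hydroxyl should not be acylated under these conditions, and pyridine at 0 °C should be too weak a base to eliminate acetic acid across C7–C8.

**Compound list**

1 | methyl acetoacetate | COC(=O)CC(C)=O | starting material
2 | allyl bromide | C=CCBr | starting material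
3 | sodium lithium dianion of methyl acetoacetate | [Na+].[Li+].[CH2-]C(=O)[CH-]C(=O)OC | intermediate
4 | methyl 3-oxohept-6-enoate | COC(=O)CC(=O)CCC=C | intermediate
5 | methyl 2-[2-(but-3-en-1-yl)-1,3-dioxolan-2-yl]acetate | COC(=O)CC1(CCC=C)OCCO1 | intermediate
6 | methyl 2-{2-[2-(oxiran-2-yl)ethyl]-1,3-dioxolan-2-yl}acetate (racemic) | COC(=O)CC1(CCC2CO2)OCCO1 | intermediate
7 | 1-heptyne | CCCCCC#C | starting material
8 | lithium hept-1-yn-1-ide | [Li]C#CCCCCC | intermediate
9 | methyl 2-[2-(3-hydroxyundec-5-yn-1-yl)-1,3-dioxolan-2-yl]acetate (racemic) | CCCCCC#CCC(O)CCC1(CC(=O)OC)OCCO1 | intermediate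
10 | methyl 2-{2-[(5Z)-3-hydroxyundec-5-en-1-yl]-1,3-dioxolan-2-yl}acetate (racemic) | CCCCC/C=C\CC(O)CCC1(CC(=O)OC)OCCO1 | intermediate
11 | 2-{2-[(5Z)-3-hydroxyundec-5-en-1-yl]-1,3-dioxolan-2-yl}acetic acid (racemic) | CCCCC/C=C\CC(O)CCC1(CC(=O)O)OCCO1 | intermediate
12 | (8Z)-3,3-(ethylenedioxy)-6-oxotetradec-8-enoic acid (achiral keto acid) | CCCCC/C=C\CC(=O)CCC1(CC(=O)O)OCCO1 | intermediate
13 | mixed anhydride of 12 with p-toluenesulfonic acid | CCCCC/C=C\CC(=O)CCC1(CC(=O)OS(=O)(=O)c2ccc(C)cc2)OCCO1 | intermediate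
14 | N-acyl isothiouronium tosylate from 12 and (S)-homobenzotetramisole | CCCCC/C=C\CC(=O)CCC1(CC(=O)[N+]2=C3Sc4ccccc4N3CC[C@H]2c2ccccc2)OCCO1.Cc1ccc(cc1)S(=O)(=O)[O-] | intermediate
15 | (1R,5S)-5-[(2Z)-oct-2-en-1-yl]spiro[6-oxabicyclo[3.2.0]heptane-2,2'-[1,3]dioxolan]-7-one (cis-fused β-lactone) | CCCCC/C=C\C[C@@]12CCC3(OCCO3)[C@@H]1C(=O)O2 | intermediate
16 | (6R,7S)-7-hydroxy-N-methoxy-N-methyl-7-[(2Z)-oct-2-en-1-yl]-1,4-dioxaspiro[4.4]nonane-6-carboxamide | CCCCC/C=C\C[C@@]1(O)CCC2(OCCO2)[C@@H]1C(=O)N(C)OC | intermediate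
17 | (6R,7S)-7-[(tert-butyldimethylsilyl)oxy]-N-methoxy-N-methyl-7-[(2Z)-oct-2-en-1-yl]-1,4-dioxaspiro[4.4]nonane-6-carboxamide | CCCCC/C=C\C[C@@]1(O[Si](C)(C)C(C)(C)C)CCC2(OCCO2)[C@@H]1C(=O)N(C)OC | intermediate
18 | 4-bromo-1,1,1-trimethoxybutane | COC(OC)(OC)CCCBr | starting material
19 | lithium acetylide–ethylenediamine complex | [Li]C#C.NCCN | starting material
20 | 6,6,6-trimethoxyhex-1-yne | COC(OC)(OC)CCCC#C | intermediate
21 | lithium 6,6,6-trimethoxyhex-1-yn-1-ide | [Li]C#CCCCC(OC)(OC)OC | intermediate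
22 | ynone from 17 and 21 with C1 still the trimethyl ortho ester (ring as in 17) | CCCCC/C=C\C[C@@]1(O[Si](C)(C)C(C)(C)C)CCC2(OCCO2)[C@@H]1C(=O)C#CCCCC(OC)(OC)OC | intermediate
23 | methyl 7-{7-[(tert-butyldimethylsilyl)oxy]-7-[(2Z)-oct-2-en-1-yl]-1,4-dioxaspiro[4.4]nonan-6-yl}-7-oxohept-5-ynoate (ring as in 17) | CCCCC/C=C\C[C@@]1(O[Si](C)(C)C(C)(C)C)CCC2(OCCO2)[C@@H]1C(=O)C#CCCCC(=O)OC | intermediate
24 | methyl (7R)-7-{7-[(tert-butyldimethylsilyl)oxy]-7-[(2Z)-oct-2-en-1-yl]-1,4-dioxaspiro[4.4]nonan-6-yl}-7-hydroxyhept-5-ynoate (ring as in 17) | CCCCC/C=C\C[C@@]1(O[Si](C)(C)C(C)(C)C)CCC2(OCCO2)[C@@H]1[C@H](C#CCCCC(=O)OC)O | intermediate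
25 | methyl (5Z,7S)-7-{7-[(tert-butyldimethylsilyl)oxy]-7-[(2Z)-oct-2-en-1-yl]-1,4-dioxaspiro[4.4]nonan-6-yl}-7-hydroxyhept-5-enoate (ring as in 17) | CCCCC/C=C\C[C@@]1(O[Si](C)(C)C(C)(C)C)CCC2(OCCO2)[C@@H]1[C@H](/C=C\CCCC(=O)OC)O | intermediate
26 | methyl (5Z,7S)-7-[(tert-butyldimethylsilyl)oxy]-7-{7-[(tert-butyldimethylsilyl)oxy]-7-[(2Z)-oct-2-en-1-yl]-1,4-dioxaspiro[4.4]nonan-6-yl}hept-5-enoate (ring as in 17) | CCCCC/C=C\C[C@@]1(O[Si](C)(C)C(C)(C)C)CCC2(OCCO2)[C@@H]1[C@H](/C=C\CCCC(=O)OC)O[Si](C)(C)C(C)(C)C | intermediate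
27 | bis-silyl C9 ketone: methyl (5Z,7S)-7-[(tert-butyldimethylsilyl)oxy]-7-{(1R,2S)-2-[(tert-butyldimethylsilyl)oxy]-2-[(2Z)-oct-2-en-1-yl]-5-oxocyclopentyl}hept-5-enoate | CCCCC/C=C\C[C@@]1(O[Si](C)(C)C(C)(C)C)CCC(=O)[C@@H]1[C@H](/C=C\CCCC(=O)OC)O[Si](C)(C)C(C)(C)C | intermediate
28 | trimethylsilyl enol ether of 27 across C9=C10 | CCCCC/C=C\C[C@@]1(O[Si](C)(C)C(C)(C)C)CC=C(O[Si](C)(C)C)[C@@H]1[C@H](/C=C\CCCC(=O)OC)O[Si](C)(C)C(C)(C)C | intermediate
29 | 10-chloro ketone (both C10 epimers; C7, C8, C12 as in 27) | CCCCC/C=C\C[C@@]1(O[Si](C)(C)C(C)(C)C)CC(Cl)C(=O)[C@@H]1[C@H](/C=C\CCCC(=O)OC)O[Si](C)(C)C(C)(C)C | intermediate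
30 | lithium enolate of 29 across C9=C10 | CCCCC/C=C\C[C@@]1(O[Si](C)(C)C(C)(C)C)CC(Cl)=C(O[Li])[C@@H]1[C@H](/C=C\CCCC(=O)OC)O[Si](C)(C)C(C)(C)C | intermediate
31 | 10-chloro-10-(phenylselanyl) ketone | CCCCC/C=C\C[C@@]1(O[Si](C)(C)C(C)(C)C)CC(Cl)([Se]c2ccccc2)C(=O)[C@@H]1[C@H](/C=C\CCCC(=O)OC)O[Si](C)(C)C(C)(C)C | intermediate
32 | selenoxide of 31 | CCCCC/C=C\C[C@@]1(O[Si](C)(C)C(C)(C)C)CC(Cl)([Se](=O)c2ccccc2)C(=O)[C@@H]1[C@H](/C=C\CCCC(=O)OC)O[Si](C)(C)C(C)(C)C | intermediate
33 | bis-silyl chloro enone (7S,8R,12S) | CCCCC/C=C\C[C@@]1(O[Si](C)(C)C(C)(C)C)C=C(Cl)C(=O)[C@@H]1[C@H](/C=C\CCCC(=O)OC)O[Si](C)(C)C(C)(C)C | intermediate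
34 | 7-O-deacetylpunaglandin 8 (7S,8R,12S) | CCCCC/C=C\C[C@@]1(O)C=C(Cl)C(=O)[C@@H]1[C@H](/C=C\CCCC(=O)OC)O | intermediate
35 | punaglandin 8 (7S,8R,12S) | CCCCC/C=C\C[C@@]1(O)C=C(Cl)C(=O)[C@@H]1[C@H](/C=C\CCCC(=O)OC)OC(C)=O | target

**Step count and risks**

Total step count: 20 (19 in the main line and the one-step preparation of 20).
Longest linear sequence: 19 steps from methyl acetoacetate (steps 1–10 and 12–20).

Steps most likely to fail:

1. Step 8. The catalyst-bound enolate may add to a ketone flanked by two methylene groups slowly and with poor enantioface discrimination. The fallback gives up asymmetric catalysis and separates diastereomers later; it sets out from 12 and comes back at 24. Keto acid 12 is cyclised under the same activation with TsCl, i-Pr2NEt and LiCl, but with achiral 4-pyrrolidinopyridine as the Lewis base. The reaction passes through the N-acyl-4-pyrrolidinopyridinium tosylate F1 and gives the racemic lactone, that is 15 together with its (1S,5R)-enantiomer F2. Lactone opening, silylation and acetylide addition are run on the racemate as in the main route and give, beside 16, 17, 22 and 23, the enantiomeric hydroxy amide F3, the enantiomeric silyl ether F4, the enantiomeric ortho ester ynone F5 and the enantiomeric ynone F6. Transfer hydrogenation with the (R,R)-ruthenium catalyst of the main route should set C7 as R in both ynone enantiomers, so that the racemate becomes two diastereomers, 24 and the (7R)-propargylic alcohol with the mirror-image ring F7. These are separated by chromatography, and 24 goes on into the Lindlar reduction.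

2. Step 13. Hydride transfer to a carbonyl next to a methine that lies between two fully substituted carbons may be slow, and the ring may oppose the facial preference of the catalyst. The fallback uses substrate chelation in place of reagent control; it sets out from 16 and comes back at 26. Hydroxy amide 16 is not silylated: three equivalents of acetylide 21 and the same acidic work-up give, through the hydroxy ortho ester ynone F8, the β-hydroxy ynone F9. Zn(BH4)2 in Et2O at −40 °C ties the C12 hydroxyl and the C7 carbonyl into a six-membered zinc chelate cis-fused to the cyclopentane and should deliver hydride to its convex face, the side of the C8 hydrogen, which gives the (7R)-propargylic diol F10 with the C7 configuration of 24. Lindlar reduction gives the (5Z,7S)-allylic diol F11, and an excess of TBSOTf with 2,6-lutidine silylates both hydroxyls to give 26.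

3. Step 18. The second deprotonation may take the C8 proton in place of the C10 proton and expel a silyloxy group, or the crowded chloro enolate may be selenenylated slowly. The fallback makes the enone first and brings in chlorine through an epoxide; it sets out from 27 and comes back at 33. Silyl enol ether 28, made from 27 as in the main route, is dehydrogenated with Pd(OAc)2 in MeCN (Saegusa–Ito oxidation) to the bis-silyl C10=C11 enone F12. Alkaline H2O2 in MeOH at −20 °C epoxidises only this electron-poor double bond and gives the bis-silyl 10,11-epoxy ketone F13. Anhydrous HCl in CHCl3 at 0 °C opens the epoxide at C10, the carbon α to the carbonyl, to the bis-silyl 10-chloro-11-hydroxy ketone F14, which loses water to give 33.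

**Further compounds**

F1 | step 8 | N-acyl-4-pyrrolidinopyridinium tosylate from 12 | CCCCC/C=C\CC(=O)CCC1(CC(=O)[n+]2ccc(cc2)N2CCCC2)OCCO1.Cc1ccc(cc1)S(=O)(=O)[O-]
F2 | step 8 | (1S,5R)-lactone, enantiomer of 15 | CCCCC/C=C\C[C@]12CCC3(OCCO3)[C@H]1C(=O)O2
F3 | step 8 | (6S,7R)-hydroxy amide, enantiomer of 16 | CCCCC/C=C\C[C@]1(O)CCC2(OCCO2)[C@H]1C(=O)N(C)OC
F4 | step 8 | (6S,7R)-silyl ether, enantiomer of 17 | CCCCC/C=C\C[C@]1(O[Si](C)(C)C(C)(C)C)CCC2(OCCO2)[C@H]1C(=O)N(C)OC
F5 | step 8 | enantiomer of ortho ester ynone 22 | CCCCC/C=C\C[C@]1(O[Si](C)(C)C(C)(C)C)CCC2(OCCO2)[C@H]1C(=O)C#CCCCC(OC)(OC)OC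
F6 | step 8 | enantiomer of ynone 23 | CCCCC/C=C\C[C@]1(O[Si](C)(C)C(C)(C)C)CCC2(OCCO2)[C@H]1C(=O)C#CCCCC(=O)OC
F7 | step 8 | (7R)-propargylic alcohol with the mirror-image ring, diastereomer of 24 | CCCCC/C=C\C[C@]1(O[Si](C)(C)C(C)(C)C)CCC2(OCCO2)[C@H]1[C@H](C#CCCCC(=O)OC)O
F8 | step 13 | hydroxy ortho ester ynone from 16 and 21 | CCCCC/C=C\C[C@@]1(O)CCC2(OCCO2)[C@@H]1C(=O)C#CCCCC(OC)(OC)OC
F9 | step 13 | β-hydroxy ynone, methyl 7-{7-hydroxy-7-[(2Z)-oct-2-en-1-yl]-1,4-dioxaspiro[4.4]nonan-6-yl}-7-oxohept-5-ynoate | CCCCC/C=C\C[C@@]1(O)CCC2(OCCO2)[C@@H]1C(=O)C#CCCCC(=O)OC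
F10 | step 13 | (7R)-propargylic diol | CCCCC/C=C\C[C@@]1(O)CCC2(OCCO2)[C@@H]1[C@H](C#CCCCC(=O)OC)O
F11 | step 13 | (5Z,7S)-allylic diol | CCCCC/C=C\C[C@@]1(O)CCC2(OCCO2)[C@@H]1[C@H](/C=C\CCCC(=O)OC)O
F12 | step 18 | bis-silyl C10=C11 enone | CCCCC/C=C\C[C@@]1(O[Si](C)(C)C(C)(C)C)C=CC(=O)[C@@H]1[C@H](/C=C\CCCC(=O)OC)O[Si](C)(C)C(C)(C)C
F13 | step 18 | bis-silyl 10,11-epoxy ketone | CCCCC/C=C\C[C@@]1(O[Si](C)(C)C(C)(C)C)C2OC2C(=O)[C@@H]1[C@H](/C=C\CCCC(=O)OC)O[Si](C)(C)C(C)(C)C
F14 | step 18 | bis-silyl 10-chloro-11-hydroxy ketone | CCCCC/C=C\C[C@@]1(O[Si](C)(C)C(C)(C)C)C(O)C(Cl)C(=O)[C@@H]1[C@H](/C=C\CCCC(=O)OC)O[Si](C)(C)C(C)(C)C
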